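## Structural features

The target (29) is built from three units: a 2,6-diaryl-3,7-dioxabicyclo[3.3.0]octane (ring D = C1–C2–O3–C4–C5, ring E = C1–C8–O7–C6–C5), a syringyl ring F on C6, and a 2-aryl-3-(hydroxymethyl)-7-methoxy-2,3-dihydrobenzofuran (benzo ring B, dihydrofuran ring C with O1', C2', C3', guaiacyl ring A on C2') bonded through C5' to C2. Six stereocentres fall into two clusters: the contiguous chain C2–C1–C5–C6 (1R,2S,5R,6S; rings D and E cis-fused, both aryl groups exo) and the pair C2'/C3' (2'S,3'S, aryl and hydroxymethyl cis). Ring B lies between the clusters, so neither can steer the other. C2–O3, C6–O7 and C2'–O1' are all benzylic ethers of para-oxygenated arenes: acid ionises them (epimerisation of the furofuran, cis-to-trans isomerisation of ring C), hydrogenolysis can cleave them, and once a para phenol is free, base can open them through quinone methides. The cis arrangement on ring C is the less stable one, and at the ester stage through which it is made C3' is also epimerisable by base. The real difficulty is therefore not the furofuran, whose relative configuration is the thermodynamically preferred one, but making the contra-thermodynamic cis ring C as one enantiomer and carrying it through a furofuran synthesis that sets the remote cluster in the right absolute sense without acid. The key step uses the fact that O1' is para to C5': with ring E held at the lactone level (C8=O), a C1=C2 double bond is a polarised arylidene lactone, the hydroxyl on C4 can close ring D by forming C2–O3, and the short tether C5–C4–O3 allows only a cis-fused bridgehead C1, so C5 and C6, set early, dictate C1 and C2.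

## Logic of the disconnections

29 ⇒ 28. The two aryl O–CH2Ph bonds are cut last. The phenols stay masked to the end because a free para phenol makes C2–O3, C6–O7 and C2'–O1' base-labile. Only aryl benzyl ethers are left at this stage, so the forward hydrogenolysis can be brief and neutral; it must be stopped before the ring benzylic C–O bonds react.

28 ⇒ 25 (through 26 and 27). The C8–O7 bond of ring E and the O–Si bond of the ring C side chain are cut. Ring E is closed by displacement at the primary carbon C8, so the C6–O bond and every stereocentre stay untouched and no acid is needed. The side-chain hydroxyl is carried as a silyl ether, not a benzyl ether, so that it is freed by fluoride while the phenols are still protected. The forward step must activate the primary C8 hydroxyl in preference to the secondary benzylic C6 hydroxyl.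

25 ⇒ 24. This is a redox change at C8 only. The C8 carbonyl is the activating group of the key step and is removed immediately afterwards. The forward reduction must be faster than enolisation at C1, which would reopen ring D.

24 ⇒ 23. The C2–O3 bond is cut. This removes ring D and the stereocentres C1 and C2 in one stroke and leaves a planar arylidene lactone in which C1 has no configuration to set. The forward step is a 5-endo conjugate addition that has to be reversible, chemoselective for C2 over the lactone carbonyl C8, and run with a base too weak to move the double bond into the ring. For that reason the free C4 hydroxyl is revealed only in 23, under non-basic conditions.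

23 ⇒ 22 ⇒ 9 + 19. The O–Si bond at C4–O and then the C1=C2 bond are cut. The double bond is the most convergent junction: it joins two enantiopure halves of similar size, each with one stereocluster, and the configuration created at C1 during the addition is erased on dehydration. The demands are E geometry and two silyl groups of different stability (on C4–O in 9, on the ring C side chain in 19).

9 ⇒ 8 ⇒ 7 ⇒ 6 (through 5) ⇒ 3 + 4. After the O–Si bond and two redox changes at C4 (CH2OH ⇐ CO2H ⇐ imide), the C5–C6 bond and the lactone bond C8–O7 are cut together. C5/C6 is an aldol relationship, and a syn aldol maps onto the 4,5-trans lactone, so one auxiliary-controlled transition state sets both centres. This gives the pair 3 and 4. The forward sequence needs chemoselective cleavage of the imide and reduction of the acid beside the lactone.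

3 ⇒ 1 + 2. The N–acyl bond is cut; the forward step is a standard acylation.

19 ⇒ 18 ⇒ 17 ⇒ 16. The C5'–CHO bond (formyl from bromide), the O–Si bond and the oxidation level of the C3' substituent are retraced. Bromine is an inert placeholder for the formyl group through the carbene chemistry, and the ester is what makes the carbene accessible. The ester must be reduced without base, because the cis ester epimerises at C3'.

16 ⇒ 15. The C2'–C3' bond of ring C is cut. A concerted carbene insertion into the benzylic C–H bond is a kinetic, catalyst-controlled way to the cis isomer and takes the fragment back to an achiral diazo ester. It demands a chiral dirhodium catalyst, low temperature and suppression of ylide pathways.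

15 ⇒ 14 ⇒ 13 ⇒ 12 ⇒ 10 + 11. The diazo group, then the one-carbon homologation (the C=C bond of 13 made from the formyl group of 12), then the aryl O–CH2 bond are cut. 10 already carries bromine para and methoxy ortho to the hydroxyl. The homologation has to avoid acid, because the aryl p-alkoxybenzyl ether of 12–15 is acid-labile.

## Other disconnections considered

Alternative 1: The cut is at C3a'–C7a' and C6'–C7' of ring B. Ring B is taken apart into a furan (C3a', C4', C5', C6') and an ethynyl ether (C7a', C7'). The precursor is the furan–yne A2 and the product is the phenol A1. In the forward step a cationic gold catalyst such as Ph3PAuNTf2 (monovalent gold) activates the ynol ether, the furan attacks, and the arene oxide cascade moves the furan oxygen to C7', closing rings B and C together.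
- In its favour: the C2'/C3' pair would be set in an open chain (an anti aldol would do) and is never next to a carbonyl group once ring C exists. On the security of C3' this alternative is the equal or the better of the chosen plan, which passes through the epimerisable ester 16. The C7' oxygen emerges as the only free phenol, so its methylation is unambiguous.
- Against it here: a secondary benzylic ynol ether with an electron-rich aryl group is hard to prepare. Once gold has turned the alkyne into a ketene-like cation, the C2'–O1' bond is expected to ionise easily, which would erase the cis relationship. The sense of oxygen transfer with a 2,4-disubstituted furan is uncertain.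
- Comparison: it solves only the dihydrobenzofuran half, so a furofuran construction such as step 16 is still needed. A1 needs methylation, desilylation and oxidation before it is equivalent to 19, and A2 is itself about six steps from simple materials, so there is no gain over the eight steps to 19. Mechanistically, the carbene insertion of step 10 has closer precedent on benzyl aryl ethers.

Alternative 2: The cut is at C5–C6 and C1–C2. In the forward step the lithiated dithiane A5 adds to the chiral butenolide A4 anti to the menthyloxy group, and the lactone enolate is trapped by the aldehyde A6 anti to the new substituent, giving A3.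
- In its favour: three components, two C–C bonds and both ring-fusion carbons come together in one flask under control of a cheap auxiliary, and the reaction type is established for lignans. On convergence and on precedent of the key step this alternative is better than the chosen plan. The trans relationship of C1 and C5 in A3 is the correct one for the cis-fused furofuran, which makes it the equal of the chosen plan on that point.
- Against it here: in A3, C6 is a dithioketal carbon and C2 a carbinol of undefined configuration, so both benzylic ether centres remain to be made. That requires dithiane cleavage (HgCl2 or an oxidant beside three electron-rich arenes), ketone reduction, reduction of the acetal lactone and two benzylic etherifications that run through cations under acid. That acid is exactly what the cis ring C cannot be expected to tolerate.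
- Comparison: about six steps from A3 to 29, comparable with the six steps from 9 + 19. The chosen plan forms C2–O3 under base and sets C6 by an aldol reaction.

Alternative 3: The cut is at C1–C5 and C6–O7. In the forward step Cp2TiCl (trivalent titanium) opens the epoxide of the ether A8 homolytically, the C1 radical closes 5-exo onto the alkene to make ring D, and iodine converts the C6 benzylic intermediate into a cation or iodide that the C8 alkoxide captures to make ring E, giving A7.
- In its favour: both tetrahydrofuran rings arise from one open-chain ether, and C8 is already at the ether oxidation level. On redox economy and on the number of steps after the key step (deprotections only) this alternative is better than the chosen plan. The reaction type is known for furofuran lignans.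
- Against it here: C1, C5 and C6 would all arise under substrate control from the single centre C2, and mixtures at C1/C2 and at C6 are to be expected. A8 needs an enantioenriched C2 carbinol (resolution or asymmetric vinyl addition, then epoxidation) and a labile sinapyl-type allyl ether. Iodine treatment releases HI beside the acid-labile ring C, and the metal is stoichiometric.
- Comparison: the chosen plan is longer, but it ties each centre to a defined control element: the auxiliary for C5/C6, and ring constraint and equilibration for C1/C2.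

Key step: step 16

Conventions and assumptions:
- SyrBn = 4-benzyloxy-3,5-dimethoxyphenyl. DHB = (2S,3S)-2-(4-benzyloxy-3-methoxyphenyl)-3-[(tert-butyldiphenylsilyloxy)methyl]-7-methoxy-2,3-dihydrobenzofuran-5-yl (2,3-cis).
- Assumption: 4 and 11, the O-benzyl derivatives of syringaldehyde and of vanillyl alcohol, are bought as catalogue compounds.
- Assumption: Rh2(R-PTTL)4 is taken to deliver the (2S,3R) cis ester 16; should the sense be opposite, Rh2(S-PTTL)4 is used with no other change.
- Metal enolates and the aryllithium are treated as activated forms of numbered compounds and are not numbered separately.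

## Route

Step 1
Reactants: 1 (S)-4-benzyloxazolidin-2-one; 2 methyl 4-chloro-4-oxobutanoate
Product: 3 (S)-4-benzyl-3-(4-methoxy-4-oxobutanoyl)oxazolidin-2-one
Conditions: n-BuLi, THF, −78 °C; then 2, −78 to 0 °C
Reagents that add atoms: none
Why: N-acylation of the lithiated oxazolidinone by the acid chloride; the methyl ester does not compete at −78 °C.

Step 2
Reactants: 3 (S)-4-benzyl-3-(4-methoxy-4-oxobutanoyl)oxazolidin-2-one; 4 4-benzyloxy-3,5-dimethoxybenzaldehyde
Product: 6 (S)-4-benzyl-3-[(2S,3S)-2-(4-benzyloxy-3,5-dimethoxyphenyl)-5-oxotetrahydrofuran-3-carbonyl]oxazolidin-2-one (2,3-trans lactone), via syn aldol adduct 5 (not isolated)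
Conditions: Bu2BOTf, i-Pr2NEt, CH2Cl2, 0 °C; then 4, −78 °C to rt; pH 7 buffer (NaH2PO4/Na2HPO4), H2O2, MeOH, 0 °C
Reagents that add atoms: none
Why: Evans syn aldol reaction: the Z boron enolate of the imide carbonyl reacts through a chair transition state on the face away from the benzyl group of the auxiliary, which sets the future C6 and C5 (both S in 5). In the syn aldolate the oxygen and the ester arm are gauche, so closure onto the methyl ester should give the trans lactone.

Step 3
Reactants: 6 (S)-4-benzyl-3-[(2S,3S)-2-(4-benzyloxy-3,5-dimethoxyphenyl)-5-oxotetrahydrofuran-3-carbonyl]oxazolidin-2-one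
Product: 7 (2S,3S)-2-(4-benzyloxy-3,5-dimethoxyphenyl)-5-oxotetrahydrofuran-3-carboxylic acid (trans)
Conditions: LiOH, H2O2, THF/H2O, 0 °C; Na2SO3; HCl to pH 2
Reagents that add atoms: hydrogen peroxide (acting as LiOOH), OO
Why: Hydroperoxide cleaves the exocyclic imide carbonyl selectively and the auxiliary is recovered. Any lactone opened by hydroxide recloses on acidification, and the trans acid is also the more stable epimer.

Step 4
Reactants: 7 (2S,3S)-2-(4-benzyloxy-3,5-dimethoxyphenyl)-5-oxotetrahydrofuran-3-carboxylic acid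
Product: 8 (4R,5S)-5-(4-benzyloxy-3,5-dimethoxyphenyl)-4-(hydroxymethyl)dihydrofuran-2(3H)-one (trans)
Conditions: BH3·SMe2, THF, 0 °C to rt; MeOH
Reagents that add atoms: none
Why: Borane reduces a carboxylic acid through its acyloxyborane far faster than a lactone, and the medium is not basic, so the lactone should neither be reduced nor migrate to the new hydroxyl.

Step 5
Reactants: 8 (4R,5S)-5-(4-benzyloxy-3,5-dimethoxyphenyl)-4-(hydroxymethyl)dihydrofuran-2(3H)-one
Product: 9 (4R,5S)-5-(4-benzyloxy-3,5-dimethoxyphenyl)-4-[(tert-butyldimethylsilyloxy)methyl]dihydrofuran-2(3H)-one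
Conditions: TBSCl, imidazole, CH2Cl2, 0 °C
Reagents that add atoms: tert-butyldimethylsilyl chloride, CC(C)(C)[Si](C)(C)Cl
Why: Silylation of the primary alcohol blocks acyl migration of the lactone and protects the hydroxyl for the enolate chemistry of step 14.

Step 6
Reactants: 10 5-bromo-2-hydroxy-3-methoxybenzaldehyde; 11 (4-benzyloxy-3-methoxyphenyl)methanol
Product: 12 2-[(4-benzyloxy-3-methoxyphenyl)methoxy]-5-bromo-3-methoxybenzaldehyde
Conditions: PPh3, DIAD, THF, 0 °C to rt
Reagents that add atoms: none
Why: Mitsunobu etherification: the hydrogen-bonded salicylaldehyde phenol is acidic enough to serve as the pronucleophile, and the primary benzylic alcohol is activated without passing through the labile benzylic halide.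

Step 7
Reactants: 12 2-[(4-benzyloxy-3-methoxyphenyl)methoxy]-5-bromo-3-methoxybenzaldehyde
Product: 13 1-[(4-benzyloxy-3-methoxyphenyl)methoxy]-4-bromo-2-methoxy-6-(2-methoxyethenyl)benzene (E/Z mixture)
Conditions: MeOCH2PPh3Cl, KOt-Bu, THF, 0 °C to rt
Reagents that add atoms: (methoxymethyl)triphenylphosphonium chloride, COC[P+](c1ccccc1)(c1ccccc1)c1ccccc1.[Cl-]
Why: Wittig olefination of a non-enolisable aldehyde with the methoxymethylene ylide adds the missing carbon; the alkene geometry is irrelevant.

Step 8
Reactants: 13 1-[(4-benzyloxy-3-methoxyphenyl)methoxy]-4-bromo-2-methoxy-6-(2-methoxyethenyl)benzene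
Product: 14 methyl 2-[2-[(4-benzyloxy-3-methoxyphenyl)methoxy]-5-bromo-3-methoxyphenyl]acetate
Conditions: C5H5NH[CrO3Cl], NaOAc, 4 Å molecular sieves, CH2Cl2, rt
Reagents that add atoms: pyridinium chlorochromate, [O-][Cr](=O)(=O)Cl.c1cc[nH+]cc1
Why: Chlorochromate oxidation of an enol ether that bears a hydrogen on the alkoxy carbon gives the ester directly. The acetate buffer keeps the medium from cleaving the acid-labile aryl p-alkoxybenzyl ether.

Step 9
Reactants: 14 methyl 2-[2-[(4-benzyloxy-3-methoxyphenyl)methoxy]-5-bromo-3-methoxyphenyl]acetate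
Product: 15 methyl 2-[2-[(4-benzyloxy-3-methoxyphenyl)methoxy]-5-bromo-3-methoxyphenyl]-2-diazoacetate
Conditions: 4-acetamidobenzenesulfonyl azide, DBU, MeCN, 0 °C to rt
Reagents that add atoms: 4-acetamidobenzenesulfonyl azide, CC(=O)Nc1ccc(cc1)S(=O)(=O)N=[N+]=[N-]
Why: Regitz diazo transfer to the enolate of an arylacetate, the standard entry to aryl diazoacetates.

Step 10
Reactants: 15 methyl 2-[2-[(4-benzyloxy-3-methoxyphenyl)methoxy]-5-bromo-3-methoxyphenyl]-2-diazoacetate
Product: 16 methyl (2S,3R)-2-(4-benzyloxy-3-methoxyphenyl)-5-bromo-7-methoxy-2,3-dihydrobenzofuran-3-carboxylate (2,3-cis)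
Conditions: Rh2(R-PTTL)4 (1 mol %), toluene, −60 °C
Reagents that add atoms: none
Why: Intramolecular 1,5 C–H insertion of the dirhodium carbene (divalent rhodium carboxylate dimer) into the benzylic ether C–H bond, activated by O1' and the para-alkoxy aryl group. The concerted insertion is expected to give the kinetic cis product, with C2' and C3' set by the chiral carboxylate ligands.

Step 11
Reactants: 16 methyl (2S,3R)-2-(4-benzyloxy-3-methoxyphenyl)-5-bromo-7-methoxy-2,3-dihydrobenzofuran-3-carboxylate
Product: 17 [(2S,3S)-2-(4-benzyloxy-3-methoxyphenyl)-5-bromo-7-methoxy-2,3-dihydrobenzofuran-3-yl]methanol (cis)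
Conditions: i-Bu2AlH, CH2Cl2, −78 to −20 °C; aq. potassium sodium tartrate
Reagents that add atoms: none
Why: Reduction of the ester by a non-basic hydride at low temperature avoids enolisation at C3', so the cis relationship should be kept; the aryl bromide is inert.

Step 12
Reactants: 17 [(2S,3S)-2-(4-benzyloxy-3-methoxyphenyl)-5-bromo-7-methoxy-2,3-dihydrobenzofuran-3-yl]methanol
Product: 18 tert-butyl{[(2S,3S)-2-(4-benzyloxy-3-methoxyphenyl)-5-bromo-7-methoxy-2,3-dihydrobenzofuran-3-yl]methoxy}diphenylsilane
Conditions: TBDPSCl, imidazole, DMF, rt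
Reagents that add atoms: tert-butyl(chloro)diphenylsilane, CC(C)(C)[Si](Cl)(c1ccccc1)c1ccccc1
Why: The silyl ether withstands n-BuLi, LiN(SiMe3)2 and LiAlH4, outlasts the TBS ether of 9 toward HF·pyridine, and leaves later with fluoride instead of hydrogenolysis.

Step 13
Reactants: 18 tert-butyl{[(2S,3S)-2-(4-benzyloxy-3-methoxyphenyl)-5-bromo-7-methoxy-2,3-dihydrobenzofuran-3-yl]methoxy}diphenylsilane
Product: 19 (2S,3S)-2-(4-benzyloxy-3-methoxyphenyl)-3-[(tert-butyldiphenylsilyloxy)methyl]-7-methoxy-2,3-dihydrobenzofuran-5-carbaldehyde (DHB–CHO)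
Conditions: n-BuLi, THF, −78 °C; DMF; aq. NH4Cl
Reagents that add atoms: N,N-dimethylformamide, CN(C)C=O
Why: Bromine–lithium exchange is much faster than deprotonation at −78 °C, and the aryllithium is formylated by DMF (Bouveault reaction); no acidic C–H flanks C2' or C3'.

Step 14
Reactants: 9 (4R,5S)-5-(4-benzyloxy-3,5-dimethoxyphenyl)-4-[(tert-butyldimethylsilyloxy)methyl]dihydrofuran-2(3H)-one; 19 DHB–CHO
Product: 22 (3E,4R,5S)-5-(4-benzyloxy-3,5-dimethoxyphenyl)-4-[(tert-butyldimethylsilyloxy)methyl]-3-(DHB-methylidene)dihydrofuran-2(3H)-one, via aldol adduct 20 (not isolated), via mesylate 21 (not isolated)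
Conditions: LiN(SiMe3)2, THF, −78 °C; 19; aq. NH4Cl; crude: MsCl, Et3N, CH2Cl2, 0 °C; then DBU, 0 °C to rt
Reagents that add atoms: none
Why: Aldol addition of the lactone lithium enolate anti to the C4 substituent, followed by mesylation and E1cB elimination. The elimination should give the more stable E-arylidene lactone (aryl anti to the carbonyl), and the centre formed at C1 in 20 is erased, so its ratio does not matter.

Step 15
Reactants: 22 (3E,4R,5S)-5-(4-benzyloxy-3,5-dimethoxyphenyl)-4-[(tert-butyldimethylsilyloxy)methyl]-3-(DHB-methylidene)dihydrofuran-2(3H)-one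
Product: 23 (3E,4R,5S)-5-(4-benzyloxy-3,5-dimethoxyphenyl)-4-(hydroxymethyl)-3-(DHB-methylidene)dihydrofuran-2(3H)-one
Conditions: HF·pyridine, pyridine, THF, 0 °C
Reagents that add atoms: none
Why: Buffered HF removes the primary TBS ether much faster than the TBDPS ether. No alkoxide is formed, so neither cyclisation nor acyl migration should begin before the controlled conditions of step 16.

Step 16
Reactants: 23 (3E,4R,5S)-5-(4-benzyloxy-3,5-dimethoxyphenyl)-4-(hydroxymethyl)-3-(DHB-methylidene)dihydrofuran-2(3H)-one
Product: 24 (1S,2S,5R,6S)-6-(4-benzyloxy-3,5-dimethoxyphenyl)-2-DHB-3,7-dioxabicyclo[3.3.0]octan-8-one (cis-fused; both aryl groups exo)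
Conditions: KOt-Bu (0.2 equiv), t-BuOH (2 equiv), THF (0.02 M), −20 to 0 °C; then AcOH, −20 °C
Reagents that add atoms: none
Why: Proposed new method: the potassium alkoxide of O3 adds to the benzylidene carbon C2 of the E-arylidene lactone (intramolecular oxa-Michael addition), the lactone enolate is protonated at C1 by t-BuOH and the alkoxide is regenerated, so the base is catalytic and every stage is reversible. The closest known reactions are base-mediated 5-endo-trig oxa-Michael cyclisations of hydroxy-tethered vinyl sulfones and alkylidene lactones and the quinone methide ring closures of lignan biosynthesis; a β-hydroxymethyl α-arylidene γ-lactone has not been closed in this way. Ring D closes in the 5-endo-trig mode, which should be feasible here because C4 already stands above the plane of the exocyclic alkene on the sp3 carbon C5 and because the addition is under thermodynamic control. C2 is set by attack on the alkene face that carries C4, the only face the tether reaches, which places ring B exo from the E isomer; the addition–elimination equilibrium should also funnel any Z isomer or endo adduct to the exo aryl product. C1 is set by protonation on the convex face, since the two-atom tether allows only the cis-fused bicycle, so C1 is dictated by C5. The step needs selectivity for C2 over the lactone carbonyl C8 and over deprotonation at C5. Attack at C8 would require a dioxabicyclo[2.2.1]heptane tetrahedral intermediate with the alkylidene carbon C1 as its one-atom bridge, and a hindered base in an aprotic medium gives no intermolecular path for transesterification. Catalytic KOt-Bu buffered by t-BuOH at or below 0 °C is expected to be too weak to remove the merely allylic C5 proton and move the double bond into the ring.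

Step 17
Reactants: 24 (1S,2S,5R,6S)-6-(4-benzyloxy-3,5-dimethoxyphenyl)-2-DHB-3,7-dioxabicyclo[3.3.0]octan-8-one
Product: 25 (S)-(4-benzyloxy-3,5-dimethoxyphenyl)[(3R,4R,5S)-5-DHB-4-(hydroxymethyl)tetrahydrofuran-3-yl]methanol
Conditions: LiAlH4, THF, −20 to 0 °C; aq. potassium sodium tartrate
Reagents that add atoms: none
Why: Hydride reduction of the lactone to the 1,4-diol is fast at low temperature and should outrun enolisation at C1; once C8 is reduced, ring D can no longer reopen. No C–O bond at a stereocentre is touched.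

Step 18
Reactants: 25 (S)-(4-benzyloxy-3,5-dimethoxyphenyl)[(3R,4R,5S)-5-DHB-4-(hydroxymethyl)tetrahydrofuran-3-yl]methanol
Product: 28 (1R,2S,5R,6S)-2-[(2S,3S)-2-(4-benzyloxy-3-methoxyphenyl)-3-(hydroxymethyl)-7-methoxy-2,3-dihydrobenzofuran-5-yl]-6-(4-benzyloxy-3,5-dimethoxyphenyl)-3,7-dioxabicyclo[3.3.0]octane, via primary mesylate 26 (not isolated), via silyl furofuran 27 (not isolated)
Conditions: MsCl (1.05 equiv), pyridine, CH2Cl2, 0 °C to rt; then Bu4NF, THF, rt
Reagents that add atoms: none
Why: Sulfonylation of the primary C8 hydroxyl followed by intramolecular Williamson closure (5-exo-tet) by the C6 hydroxyl makes ring E with retention at C6, and the cis placement of the two arms on ring D enforces the cis fusion. Fluoride then removes the TBDPS ether while both phenols are still benzylated, so no phenoxide stands para to a benzylic ether.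

Step 19
Reactants: 28 (1R,2S,5R,6S)-2-[(2S,3S)-2-(4-benzyloxy-3-methoxyphenyl)-3-(hydroxymethyl)-7-methoxy-2,3-dihydrobenzofuran-5-yl]-6-(4-benzyloxy-3,5-dimethoxyphenyl)-3,7-dioxabicyclo[3.3.0]octane
Product: 29 (1R,2S,5R,6S)-2-[(2S,3S)-2-(4-hydroxy-3-methoxyphenyl)-3-(hydroxymethyl)-7-methoxy-2,3-dihydrobenzofuran-5-yl]-6-(4-hydroxy-3,5-dimethoxyphenyl)-3,7-dioxabicyclo[3.3.0]octane (CNP0126146.1)
Conditions: H2 (1 atm), 10% Pd/C, EtOAc, rt; stopped at full conversion
Reagents that add atoms: none
Why: Aryl benzyl ethers are hydrogenolysed much faster than the cyclic benzylic C–O bonds in a neutral aprotic medium, so only the two phenols should be released. No acid or base is present that could isomerise ring C or the furofuran.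

## Compound list

1 | (S)-4-benzyloxazolidin-2-one | O=C1N[C@@H](Cc2ccccc2)CO1 | starting material
2 | methyl 4-chloro-4-oxobutanoate | COC(=O)CCC(Cl)=O | starting material
3 | (S)-4-benzyl-3-(4-methoxy-4-oxobutanoyl)oxazolidin-2-one | COC(=O)CCC(=O)N1[C@@H](Cc2ccccc2)COC1=O | intermediate
4 | 4-benzyloxy-3,5-dimethoxybenzaldehyde | COc1cc(C=O)cc(OC)c1OCc1ccccc1 | starting material
5 | (S)-4-benzyl-3-[(2S,3S)-3-(4-benzyloxy-3,5-dimethoxyphenyl)-3-hydroxy-2-(2-methoxy-2-oxoethyl)propanoyl]oxazolidin-2-one (syn aldol adduct, present as its boron aldolate) | O[C@H](c1cc(OC)c(OCc2ccccc2)c(OC)c1)[C@H](CC(=O)OC)C(=O)N1[C@@H](Cc2ccccc2)COC1=O | intermediate (not isolated)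
6 | (S)-4-benzyl-3-[(2S,3S)-2-(4-benzyloxy-3,5-dimethoxyphenyl)-5-oxotetrahydrofuran-3-carbonyl]oxazolidin-2-one (trans) | C1C(=O)O[C@H](c2cc(OC)c(OCc3ccccc3)c(OC)c2)[C@H]1C(=O)N1[C@@H](Cc2ccccc2)COC1=O | intermediate
7 | (2S,3S)-2-(4-benzyloxy-3,5-dimethoxyphenyl)-5-oxotetrahydrofuran-3-carboxylic acid (trans) | C1C(=O)O[C@H](c2cc(OC)c(OCc3ccccc3)c(OC)c2)[C@H]1C(=O)O | intermediate
8 | (4R,5S)-5-(4-benzyloxy-3,5-dimethoxyphenyl)-4-(hydroxymethyl)dihydrofuran-2(3H)-one (trans) | C1C(=O)O[C@H](c2cc(OC)c(OCc3ccccc3)c(OC)c2)[C@H]1CO | intermediate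
9 | (4R,5S)-5-(4-benzyloxy-3,5-dimethoxyphenyl)-4-[(tert-butyldimethylsilyloxy)methyl]dihydrofuran-2(3H)-one | C1C(=O)O[C@H](c2cc(OC)c(OCc3ccccc3)c(OC)c2)[C@H]1CO[Si](C)(C)C(C)(C)C | intermediate
10 | 5-bromo-2-hydroxy-3-methoxybenzaldehyde | COc1cc(Br)cc(C=O)c1O | starting material
11 | (4-benzyloxy-3-methoxyphenyl)methanol | COc1cc(CO)ccc1OCc1ccccc1 | starting material
12 | 2-[(4-benzyloxy-3-methoxyphenyl)methoxy]-5-bromo-3-methoxybenzaldehyde | COc1cc(Br)cc(C=O)c1OCc1ccc(OCc2ccccc2)c(OC)c1 | intermediate
13 | 1-[(4-benzyloxy-3-methoxyphenyl)methoxy]-4-bromo-2-methoxy-6-(2-methoxyethenyl)benzene (E/Z mixture) | COC=Cc1cc(Br)cc(OC)c1OCc1ccc(OCc2ccccc2)c(OC)c1 | intermediate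
14 | methyl 2-[2-[(4-benzyloxy-3-methoxyphenyl)methoxy]-5-bromo-3-methoxyphenyl]acetate | COC(=O)Cc1cc(Br)cc(OC)c1OCc1ccc(OCc2ccccc2)c(OC)c1 | intermediate
15 | methyl 2-[2-[(4-benzyloxy-3-methoxyphenyl)methoxy]-5-bromo-3-methoxyphenyl]-2-diazoacetate | COC(=O)C(=[N+]=[N-])c1cc(Br)cc(OC)c1OCc1ccc(OCc2ccccc2)c(OC)c1 | intermediate
16 | methyl (2S,3R)-2-(4-benzyloxy-3-methoxyphenyl)-5-bromo-7-methoxy-2,3-dihydrobenzofuran-3-carboxylate (cis) | COc1cc([C@H]2Oc3c(OC)cc(Br)cc3[C@H]2C(=O)OC)ccc1OCc1ccccc1 | intermediate
17 | [(2S,3S)-2-(4-benzyloxy-3-methoxyphenyl)-5-bromo-7-methoxy-2,3-dihydrobenzofuran-3-yl]methanol (cis) | COc1cc([C@H]2Oc3c(OC)cc(Br)cc3[C@H]2CO)ccc1OCc1ccccc1 | intermediate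
18 | tert-butyl{[(2S,3S)-2-(4-benzyloxy-3-methoxyphenyl)-5-bromo-7-methoxy-2,3-dihydrobenzofuran-3-yl]methoxy}diphenylsilane | COc1cc([C@H]2Oc3c(OC)cc(Br)cc3[C@H]2CO[Si](c2ccccc2)(c2ccccc2)C(C)(C)C)ccc1OCc1ccccc1 | intermediate
19 | (2S,3S)-2-(4-benzyloxy-3-methoxyphenyl)-3-[(tert-butyldiphenylsilyloxy)methyl]-7-methoxy-2,3-dihydrobenzofuran-5-carbaldehyde | COc1cc([C@H]2Oc3c(OC)cc(C=O)cc3[C@H]2CO[Si](c2ccccc2)(c2ccccc2)C(C)(C)C)ccc1OCc1ccccc1 | intermediate
20 | (3R,4R,5S)-5-(4-benzyloxy-3,5-dimethoxyphenyl)-4-[(tert-butyldimethylsilyloxy)methyl]-3-[DHB(hydroxy)methyl]dihydrofuran-2(3H)-one (3,4-trans; both carbinol epimers) | COc1cc([C@H]2Oc3c(OC)cc(C(O)[C@@H]4C(=O)O[C@H](c5cc(OC)c(OCc6ccccc6)c(OC)c5)[C@H]4CO[Si](C)(C)C(C)(C)C)cc3[C@H]2CO[Si](c2ccccc2)(c2ccccc2)C(C)(C)C)ccc1OCc1ccccc1 | intermediate (not isolated)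
21 | methanesulfonate of 20 at the carbinol oxygen | COc1cc([C@H]2Oc3c(OC)cc(C(OS(C)(=O)=O)[C@@H]4C(=O)O[C@H](c5cc(OC)c(OCc6ccccc6)c(OC)c5)[C@H]4CO[Si](C)(C)C(C)(C)C)cc3[C@H]2CO[Si](c2ccccc2)(c2ccccc2)C(C)(C)C)ccc1OCc1ccccc1 | intermediate (not isolated)
22 | (3E,4R,5S)-5-(4-benzyloxy-3,5-dimethoxyphenyl)-4-[(tert-butyldimethylsilyloxy)methyl]-3-(DHB-methylidene)dihydrofuran-2(3H)-one | COc1cc([C@H]2Oc3c(OC)cc(/C=C4/C(=O)O[C@H](c5cc(OC)c(OCc6ccccc6)c(OC)c5)[C@H]4CO[Si](C)(C)C(C)(C)C)cc3[C@H]2CO[Si](c2ccccc2)(c2ccccc2)C(C)(C)C)ccc1OCc1ccccc1 | intermediate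
23 | (3E,4R,5S)-5-(4-benzyloxy-3,5-dimethoxyphenyl)-4-(hydroxymethyl)-3-(DHB-methylidene)dihydrofuran-2(3H)-one (precursor of the key step) | COc1cc([C@H]2Oc3c(OC)cc(/C=C4/C(=O)O[C@H](c5cc(OC)c(OCc6ccccc6)c(OC)c5)[C@H]4CO)cc3[C@H]2CO[Si](c2ccccc2)(c2ccccc2)C(C)(C)C)ccc1OCc1ccccc1 | intermediate
24 | (1S,2S,5R,6S)-6-(4-benzyloxy-3,5-dimethoxyphenyl)-2-DHB-3,7-dioxabicyclo[3.3.0]octan-8-one (product of the key step) | COc1cc([C@H]2Oc3c(OC)cc([C@H]4OC[C@H]5[C@@H]4C(=O)O[C@@H]5c4cc(OC)c(OCc5ccccc5)c(OC)c4)cc3[C@H]2CO[Si](c2ccccc2)(c2ccccc2)C(C)(C)C)ccc1OCc1ccccc1 | intermediate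
25 | (S)-(4-benzyloxy-3,5-dimethoxyphenyl)[(3R,4R,5S)-5-DHB-4-(hydroxymethyl)tetrahydrofuran-3-yl]methanol | COc1cc([C@H]2Oc3c(OC)cc([C@H]4OC[C@H]([C@H](O)c5cc(OC)c(OCc6ccccc6)c(OC)c5)[C@@H]4CO)cc3[C@H]2CO[Si](c2ccccc2)(c2ccccc2)C(C)(C)C)ccc1OCc1ccccc1 | intermediate
26 | methanesulfonate of 25 at the primary hydroxyl | COc1cc([C@H]2Oc3c(OC)cc([C@H]4OC[C@H]([C@H](O)c5cc(OC)c(OCc6ccccc6)c(OC)c5)[C@@H]4COS(C)(=O)=O)cc3[C@H]2CO[Si](c2ccccc2)(c2ccccc2)C(C)(C)C)ccc1OCc1ccccc1 | intermediate (not isolated)
27 | (1R,2S,5R,6S)-6-(4-benzyloxy-3,5-dimethoxyphenyl)-2-DHB-3,7-dioxabicyclo[3.3.0]octane | COc1cc([C@H]2Oc3c(OC)cc([C@H]4OC[C@H]5[C@@H]4CO[C@@H]5c4cc(OC)c(OCc5ccccc5)c(OC)c4)cc3[C@H]2CO[Si](c2ccccc2)(c2ccccc2)C(C)(C)C)ccc1OCc1ccccc1 | intermediate (not isolated)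
28 | (1R,2S,5R,6S)-2-[(2S,3S)-2-(4-benzyloxy-3-methoxyphenyl)-3-(hydroxymethyl)-7-methoxy-2,3-dihydrobenzofuran-5-yl]-6-(4-benzyloxy-3,5-dimethoxyphenyl)-3,7-dioxabicyclo[3.3.0]octane | COc1cc([C@H]2Oc3c(OC)cc([C@H]4OC[C@H]5[C@@H]4CO[C@@H]5c4cc(OC)c(OCc5ccccc5)c(OC)c4)cc3[C@H]2CO)ccc1OCc1ccccc1 | intermediate
29 | (1R,2S,5R,6S)-2-[(2S,3S)-2-(4-hydroxy-3-methoxyphenyl)-3-(hydroxymethyl)-7-methoxy-2,3-dihydrobenzofuran-5-yl]-6-(4-hydroxy-3,5-dimethoxyphenyl)-3,7-dioxabicyclo[3.3.0]octane | COc1cc([C@H]2Oc3c(OC)cc([C@H]4OC[C@H]5[C@@H]4CO[C@@H]5c4cc(OC)c(O)c(OC)c4)cc3[C@H]2CO)ccc1O | target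

## Step count and least certain steps

Total: 19 steps (the telescoped sequences of steps 2, 14 and 18 are counted once each). Longest linear sequence: 14 steps (6 to 19). The other branch has 5 steps (1 to 5) and joins at step 14.

Step 16 (key step, proposed new method). The equilibrium may not lie far enough on the side of the bicycle, because closure gives up the push–pull conjugation of the arylidene lactone with ring B and with C8=O. Acyl migration of the lactone to O3, or slow migration of the double bond into the ring, may also drain material. Fallback with known reaction types, setting out from 23 and returning at 24: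
- 23 is treated with N-iodosuccinimide and NaHCO3 in CH2Cl2 at −20 °C. The iodonium ion opens toward the benzylic carbon C2, which is stabilised by O1', and O3 closes anti to iodine (5-endo iodoetherification of a homoallylic alcohol). This gives (1R,2R,5R,6S)-1-iodo-6-(4-benzyloxy-3,5-dimethoxyphenyl)-2-DHB-3,7-dioxabicyclo[3.3.0]octan-8-one F1, with the same face selectivity as in step 16.
- The C1–I bond is then reduced with Bu3SnH and Et3B/air in toluene at 0 °C. The C1 radical can only take hydrogen on the convex face, so the product is 24.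

Step 14. Retro-aldol cleavage of the lithium aldolate, incomplete or poorly E-selective elimination, or migration of the double bond into the ring (with loss of C5) during the DBU stage would lower the supply of 22. Fallback, setting out from 9 and returning at 22:
- 9 is treated with LiN(i-Pr)2 (2.2 equiv) and ClP(O)(OEt)2 in THF at −78 °C. The enol phosphate rearranges to the phosphonate anion, which is isolated as diethyl [(4R,5S)-5-(4-benzyloxy-3,5-dimethoxyphenyl)-4-[(tert-butyldimethylsilyloxy)methyl]-2-oxotetrahydrofuran-3-yl]phosphonate F2.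
- Horner–Wadsworth–Emmons olefination of 19 with F2 (LiCl, DBU, MeCN) gives 22 without a β-hydroxy intermediate or an elimination step.

Step 10. Stereocontrol may be eroded: the methoxy group ortho to the ether oxygen may lower the facial discrimination of the catalyst, the oxonium ylide path at O1' with benzyl shift may compete, and the cis ester can epimerise at C3' on handling. Fallback, setting out from 17 (of insufficient isomeric purity) and returning at 17:
- 17 is esterified with (S)-2-methoxy-2-phenylacetic acid (DCC, DMAP, CH2Cl2).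
- The diastereomer [(2S,3S)-2-(4-benzyloxy-3-methoxyphenyl)-5-bromo-7-methoxy-2,3-dihydrobenzofuran-3-yl]methyl (S)-2-methoxy-2-phenylacetate F3 is separated by crystallisation or chromatography.
- F3 is cleaved with K2CO3 in MeOH to pure 17. This replaces reliance on catalyst control by separation of covalent diastereomers.

Step 8. Over-oxidation is the danger: cleavage of the electron-rich enol ether double bond back to the aldehyde, or oxidation at the p-alkoxybenzylic methylene. Fallback, setting out from 12 and returning at 14: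
- van Leusen reductive cyanation of 12 (TosMIC, KOt-Bu, DME, −40 °C; then MeOH, reflux) gives 2-[2-[(4-benzyloxy-3-methoxyphenyl)methoxy]-5-bromo-3-methoxyphenyl]acetonitrile F4.
- Basic hydrolysis (KOH, EtOH/H2O, reflux) gives 2-[2-[(4-benzyloxy-3-methoxyphenyl)methoxy]-5-bromo-3-methoxyphenyl]acetic acid F5.
- Methylation with MeI and K2CO3 in DMF gives 14, with no oxidant and no acid at any stage.

Step 18. Sulfonylation may fail to discriminate the primary hydroxyl from the benzylic one, or the benzylic position may ionise, with chloride incorporation or epimerisation at C6. Fallback, setting out from 24 and returning at 27: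
- 24 is reduced with i-Bu2AlH in CH2Cl2 at −78 °C to the lactol (1S,2S,5R,6S)-6-(4-benzyloxy-3,5-dimethoxyphenyl)-2-DHB-3,7-dioxabicyclo[3.3.0]octan-8-ol F6 (anomers).
- The lactol hydroxyl is removed with Et3SiH and BF3·OEt2 in CH2Cl2 at −78 °C, giving 27. Bu4NF then gives 28 as in the route.
- This path exposes ring C briefly to a Lewis acid, which is why it is the reserve and not the first choice.

## Further compounds

F1 | step 16 | (1R,2R,5R,6S)-1-iodo-6-(4-benzyloxy-3,5-dimethoxyphenyl)-2-DHB-3,7-dioxabicyclo[3.3.0]octan-8-one | COc1cc([C@H]2Oc3c(OC)cc([C@H]4OC[C@H]5[C@]4(I)C(=O)O[C@@H]5c4cc(OC)c(OCc5ccccc5)c(OC)c4)cc3[C@H]2CO[Si](c2ccccc2)(c2ccccc2)C(C)(C)C)ccc1OCc1ccccc1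
F2 | step 14 | diethyl [(4R,5S)-5-(4-benzyloxy-3,5-dimethoxyphenyl)-4-[(tert-butyldimethylsilyloxy)methyl]-2-oxotetrahydrofuran-3-yl]phosphonate (C3 epimers) | CCOP(=O)(OCC)C1C(=O)O[C@H](c2cc(OC)c(OCc3ccccc3)c(OC)c2)[C@H]1CO[Si](C)(C)C(C)(C)C
F3 | step 10 | [(2S,3S)-2-(4-benzyloxy-3-methoxyphenyl)-5-bromo-7-methoxy-2,3-dihydrobenzofuran-3-yl]methyl (S)-2-methoxy-2-phenylacetate | COc1cc([C@H]2Oc3c(OC)cc(Br)cc3[C@H]2COC(=O)[C@@H](OC)c2ccccc2)ccc1OCc1ccccc1
F4 | step 8 | 2-[2-[(4-benzyloxy-3-methoxyphenyl)methoxy]-5-bromo-3-methoxyphenyl]acetonitrile | N#CCc1cc(Br)cc(OC)c1OCc1ccc(OCc2ccccc2)c(OC)c1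
F5 | step 8 | 2-[2-[(4-benzyloxy-3-methoxyphenyl)methoxy]-5-bromo-3-methoxyphenyl]acetic acid | OC(=O)Cc1cc(Br)cc(OC)c1OCc1ccc(OCc2ccccc2)c(OC)c1
F6 | step 18 | (1S,2S,5R,6S)-6-(4-benzyloxy-3,5-dimethoxyphenyl)-2-DHB-3,7-dioxabicyclo[3.3.0]octan-8-ol (anomers) | COc1cc([C@H]2Oc3c(OC)cc([C@H]4OC[C@H]5[C@@H]4C(O)O[C@@H]5c4cc(OC)c(OCc5ccccc5)c(OC)c4)cc3[C@H]2CO[Si](c2ccccc2)(c2ccccc2)C(C)(C)C)ccc1OCc1ccccc1
A1 | alternative 1 | (2S,3S)-2-(4-benzyloxy-3-methoxyphenyl)-3-(benzyloxymethyl)-5-(tert-butyldimethylsilyloxymethyl)-2,3-dihydrobenzofuran-7-ol (cis) | COc1cc([C@H]2Oc3c(O)cc(CO[Si](C)(C)C(C)(C)C)cc3[C@H]2COCc2ccccc2)ccc1OCc1ccccc1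
A2 | alternative 1 | 2-[(2S,3S)-1-benzyloxy-3-(4-benzyloxy-3-methoxyphenyl)-3-(ethynyloxy)propan-2-yl]-4-(tert-butyldimethylsilyloxymethyl)furan | COc1cc([C@@H](OC#C)[C@H](COCc2ccccc2)c2cc(CO[Si](C)(C)C(C)(C)C)co2)ccc1OCc1ccccc1
A3 | alternative 2 | trans,trans-3-[aryl(hydroxy)methyl]-4-[2-(4-benzyloxy-3,5-dimethoxyphenyl)-1,3-dithian-2-yl]-5-menthyloxydihydrofuran-2(3H)-one, aryl = silyl-protected cis-dihydrobenzofuran-5-yl, carbinol carbon unassigned | COc1cc([C@H]2Oc3c(OC)cc(C(O)[C@H]4C(=O)O[C@@H](O[C@@H]5C[C@H](C)CC[C@H]5C(C)C)[C@@H]4C4(c5cc(OC)c(OCc6ccccc6)c(OC)c5)SCCCS4)cc3[C@H]2CO[Si](C)(C)C(C)(C)C)ccc1OCc1ccccc1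
A4 | alternative 2 | (5R)-5-[(1R,2S,5R)-menthyloxy]furan-2(5H)-one | O=C1C=C[C@H](O[C@@H]2C[C@H](C)CC[C@H]2C(C)C)O1
A5 | alternative 2 | 2-(4-benzyloxy-3,5-dimethoxyphenyl)-1,3-dithiane | COc1cc(C2SCCCS2)cc(OC)c1OCc1ccccc1
A6 | alternative 2 | (2S,3S)-2-(4-benzyloxy-3-methoxyphenyl)-3-(tert-butyldimethylsilyloxymethyl)-7-methoxy-2,3-dihydrobenzofuran-5-carbaldehyde | COc1cc([C@H]2Oc3c(OC)cc(C=O)cc3[C@H]2CO[Si](C)(C)C(C)(C)C)ccc1OCc1ccccc1
A7 | alternative 3 | (1R,2S,5R,6S)-2-[(2S,3S)-2-(4-benzyloxy-3-methoxyphenyl)-3-(tert-butyldimethylsilyloxymethyl)-7-methoxy-2,3-dihydrobenzofuran-5-yl]-6-(4-benzyloxy-3,5-dimethoxyphenyl)-3,7-dioxabicyclo[3.3.0]octane | COc1cc([C@H]2Oc3c(OC)cc([C@H]4OC[C@H]5[C@@H]4CO[C@@H]5c4cc(OC)c(OCc5ccccc5)c(OC)c4)cc3[C@H]2CO[Si](C)(C)C(C)(C)C)ccc1OCc1ccccc1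
A8 | alternative 3 | (E)-3-(4-benzyloxy-3,5-dimethoxyphenyl)prop-2-enyl ether of the (R)-aryl(oxiran-2-yl)methanol, aryl = silyl-protected cis-dihydrobenzofuran-5-yl, epoxide carbon unassigned | COc1cc([C@H]2Oc3c(OC)cc([C@@H](OC/C=C/c4cc(OC)c(OCc5ccccc5)c(OC)c4)C4CO4)cc3[C@H]2CO[Si](C)(C)C(C)(C)C)ccc1OCc1ccccc1
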